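(The earlier runs and the new flask are calculated with made-up constants, and the scatter is random.)

Reckon Sunday's and Wednesday's flasks from the late readings of the two earlier runs.

| flask | electrophile | nucleophile | remark | time |
|---|---|---|---|---|
| green | 0.18 M | 0.26 M (fed, over 6.0 min) | run made earlier; the fed solution adds 0.50 times the starting volume |  |
| amber | 0.18 M | 0.35 M (fed, over 6.0 min) | run made earlier; the fed solution adds 0.50 times the starting volume |  |
| Sunday's | 0.18 M | 0.180 M (fed, over 6.0 min) | the fed solution adds 0.50 times the starting volume | 30 min |
| Wednesday's | 0.18 M | 0.270 M (fed, over 6.0 min) | the fed solution adds 0.50 times the starting volume | 30 min |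

| run | time / min | electrophile / % | product / % |
|---|---|---|---|
| green | 1.00 | 97.3 | 3.6 |
| green | 3.00 | 80.5 | 19.3 |
| green | 5.00 | 63.7 | 37.0 |
| green | 8.00 | 43.2 | 57.5 |
| green | 12.0 | 30.5 | 69.7 |
| green | 15.0 | 23.5 | 76.1 |
| amber | 1.33 | 92.6 | 7.7 |
| amber | 2.00 | 85.5 | 14.7 |
| amber | 3.00 | 75.1 | 25.2 |
| amber | 5.00 | 52.8 | 47.5 |
| amber | 10.0 | 21.9 | 78.0 |
| amber | 15.0 | 12.0 | 88.1 |

(each reading ± 0.5 percentage points)

1. part of the electrophile that has reacted at the end, Sunday's
2. part of the electrophile that has reacted at the end, Wednesday's
3. what raising the concentration of nucleophile from its lowest to its highest value here does to the part of the electrophile that has reacted (changes below 5 percentage points count as none) (it falls / it rises / no change)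

- every charge counts on the volume at the start, and the solution that is fed holds the whole dose
- the numbers in the tables scatter with a standard deviation of 0.5 percentage points

Let e be the electrophile left as a fraction of its charge, and d the nucleophile charge over the electrophile charge, less one. If the loss after the feed runs as κ·e·(e+d), then ln((e+d)/e) climbs steadily at κd per minute, and where d is zero, 1/e climbs at κ. The green run has d of 0.444 and the amber run 0.944. Two late readings of each give κ of 0.114 min⁻¹ in the green run and 0.109 min⁻¹ in the amber run. I take their mean, 0.111 min⁻¹, as the tail constant, an apparent second-order constant in fractions of the charge.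

The green run, read between its points, has 56.9% electrophile left at 6.0 min. I scale the reacted fraction there with the nucleophile charge, which gives 29.9% for Sunday's and 44.8% for Wednesday's. Running κ on to 30 min, with d zero on Sunday's and 0.500 on Wednesday's, I get 75.6% and 92.0% reacted.

The forecast gives 76% and 91.5%, and for the trend it rises: “Conversion therefore rises”.

The part reacted comes to 78.0% in Sunday's flask and 93.5% in Wednesday's; with more nucleophile it rises, by 15 points.

    electrophile + nucleophile → acid set free + product (k = 0.0360 L mol⁻¹ s⁻¹)
    nucleophile + acid set free ⇌ protonated nucleophile, settled at all times (K = 2000 L mol⁻¹)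
    acid set free → by-product carried off (k = 0.0970 s⁻¹)

Neither flask has come to rest at 30 min. Sunday's still holds 22% of its electrophile at 30 min and has 98.6% reacted at 300 min. Wednesday's has 100% reacted at that time, while its free nucleophile goes from 23% to 33.3% and its protonated nucleophile falls from 0.0267 M to 6.38 × 10⁻⁸ M. So the gap of 15 points at the asked time shrinks to 1.4 points at 300 min.

The neighbour of Wednesday's with 0.16 M of nucleophile has d of −0.111, the nucleophile being the limiting reagent by its charge; scaling gives 26.5% reacted at the end of the feed, and the tail constant of 0.111 min⁻¹ gives 69.9% reacted at 30 min. That flask gives 72.6%.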